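**Strategy.** The cyclohexane ring (C1, C10, C11, C12, C13, C14; briarane numbering) is disconnected at C11–C12 and C13–C14. Its C14 oxygen and C11 stand 1,4 across that ring, so they become the termini of a five-membered carbonyl ylide (C14–O–C11), and the C9 oxygen, next to C11 on the β-face, carries a vinylsilane tether that delivers C12–C13. One intramolecular (3+2) cycloaddition thus closes the carbocycle and sets C11, C12 and C14. The precursor is an acyclic γ-keto aldehyde sulfonylhydrazone from a dianionic Ireland–Claisen rearrangement. Later the oxygen bridge is cut at C11 with SmI2, the lactone is annulated by aldol chemistry and the ten-membered ring closed by metathesis.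

Key step: step 15

Remark (numbering): briarane numbering is used for all compounds: C1 (quaternary, C15 methyl), C2 (OAc), C3 (O-butyrate), C4, C5=C6 (C16 methyl on C5), C7 (lactone O), C8 (OH), C9 (OAc), C10, C11 (C20 methyl), C12 (OH), C13, C14 (OAc), C17 (OH, C18 methyl), C19 (lactone C=O); β is the face of the C15 methyl, α the face of the C14 oxygen.
Assumption: (R)-4-methoxybenzyl glycidyl ether 6 and allyl methoxymethyl ether 28 are taken as commercial.

Step 1
Reactants: 1 ethyl glyoxylate; 2 isobutene
Product: 3 ethyl (S)-2-hydroxy-4-methylpent-4-enoate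
Conditions: (S)-BINOL (10 mol %), TiCl2(OiPr)2 (10 mol %), 4 Å MS, CH2Cl2, −30 °C
Reagents that add atoms: none
Why: Titanium–BINOL-catalysed asymmetric glyoxylate–ene reaction, in which the chiral Lewis acid blocks one aldehyde face so that the C3 carbinol should form as the (S)-enantiomer and the 1,1-disubstituted alkene (C5, C16) needed for the late metathesis arises directly.

Step 2
Reactants: 3 ethyl (S)-2-hydroxy-4-methylpent-4-enoate
Product: 4 ethyl (S)-2-[(tert-butyldimethylsilyl)oxy]-4-methylpent-4-enoate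
Conditions: TBSCl, imidazole, DMF, 25 °C
Reagents that add atoms: tert-butyldimethylsilyl chloride CC(C)(C)[Si](C)(C)Cl
Why: Imidazole-promoted silylation of a secondary alcohol; the bulky, non-chelating silyl ether later enforces Felkin–Anh addition next to C3.

Step 3
Reactants: 4 ethyl (S)-2-[(tert-butyldimethylsilyl)oxy]-4-methylpent-4-enoate
Product: 5 (S)-2-[(tert-butyldimethylsilyl)oxy]-4-methylpent-4-enal
Conditions: DIBAL-H, CH2Cl2, −78 °C; Rochelle salt
Reagents that add atoms: none
Why: Partial reduction of an ester with DIBAL-H stops at the tetrahedral aluminium hemiacetal at −78 °C and should give the aldehyde on work-up without touching C3.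

Step 4
Reactants: 6 (R)-2-{[(4-methoxybenzyl)oxy]methyl}oxirane
Product: 7 (R)-1-[(4-methoxybenzyl)oxy]but-3-en-2-ol
Conditions: Me3S+ I−, n-BuLi, THF, −10 → 25 °C
Reagents that add atoms: trimethylsulfonium iodide C[S+](C)C.[I-]
Why: One-carbon homologation of a terminal epoxide to an allylic alcohol with dimethylsulfonium methylide (opening at CH2, then elimination of Me2S); the C9–O bond is not touched, so its configuration is retained.

Step 5
Reactants: 7 (R)-1-[(4-methoxybenzyl)oxy]but-3-en-2-ol
Product: 8 (R)-triethyl({1-[(4-methoxybenzyl)oxy]but-3-en-2-yl}oxy)silane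
Conditions: TESCl, imidazole, CH2Cl2, 0 °C
Reagents that add atoms: chlorotriethylsilane CC[Si](Cl)(CC)CC
Why: Silylation; the triethylsilyl ether is chosen because mild acid removes it later without loss of the tert-butyldimethylsilyl ether.

Step 6
Reactants: 8 (R)-triethyl({1-[(4-methoxybenzyl)oxy]but-3-en-2-yl}oxy)silane; 9 allyl propionate
Product: 10 (R,E)-5-[(4-methoxybenzyl)oxy]-4-[(triethylsilyl)oxy]pent-2-en-1-yl propionate
Conditions: second-generation Hoveyda–Grubbs catalyst (5 mol %), 9 (4 equiv), CH2Cl2, 40 °C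
Reagents that add atoms: none
Why: Olefin cross-metathesis of the hindered allylic ether with an excess of the unhindered partner should give the (E)-alkene as the thermodynamic product without touching the stereocentre.

Step 7
Reactants: 10 (R,E)-5-[(4-methoxybenzyl)oxy]-4-[(triethylsilyl)oxy]pent-2-en-1-yl propionate; 5 (S)-2-[(tert-butyldimethylsilyl)oxy]-4-methylpent-4-enal
Product: 12 aldol adduct (β-hydroxy ester; C1 epimer mixture), via lithium enolate 11 (not isolated)
Conditions: LDA, THF, −78 °C; then 5, −78 °C; AcOH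
Reagents that add atoms: none
Why: Lithium ester enolate aldol addition to the α-silyloxy aldehyde in the Felkin–Anh sense should give the 2,3-anti relationship (C2 R), while the α-methyl centre (C1) forms as a mixture that is erased in step 8.

Step 8
Reactants: 12 aldol adduct (β-hydroxy ester; C1 epimer mixture)
Product: 15 rearranged acid (C14 carboxylic acid), via silyl ketene acetal 13 (not isolated), via trimethylsilyl ester 14 (not isolated)
Conditions: LDA (2.5 equiv), THF, −78 °C; TMSCl, Et3N, −78 → 55 °C; then K2CO3, MeOH–H2O; citric acid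
Reagents that add atoms: none
Why: Dianionic Ireland–Claisen rearrangement in which the lithium alkoxide–enolate chelate fixes the ketene acetal geometry (C2 cis to the enolate oxygen) and the chair transition state of the (E)-allyl unit, entered anti to the C3 side of the chelate and anti to the allylic C9–O bond (matched), should set the quaternary C1 and the adjacent C10 together.

Step 9
Reactants: 15 rearranged acid (C14 carboxylic acid)
Product: 16 diol (C14 primary alcohol, free C2 hydroxyl)
Conditions: LiAlH4, THF, 0 → 25 °C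
Reagents that add atoms: none
Why: Hydride reduction of the carboxylic acid to the primary alcohol; silyl ethers, the benzyl-type ether and isolated alkenes are inert to LiAlH4.

Step 10
Reactants: 16 diol (C14 primary alcohol, free C2 hydroxyl)
Product: 17 β-hydroxy aldehyde (C14 aldehyde)
Conditions: TEMPO (10 mol %), PhI(OAc)2, CH2Cl2, 25 °C
Reagents that add atoms: none
Why: TEMPO-catalysed oxidation is selective for primary over secondary alcohols, so only C14 should become the aldehyde, which cannot enolise because C1 is quaternary.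

Step 11
Reactants: 17 β-hydroxy aldehyde (C14 aldehyde)
Product: 18 C2 acetate
Conditions: Ac2O, pyridine, DMAP (cat.), CH2Cl2, 0 °C
Reagents that add atoms: acetic anhydride CC(=O)OC(C)=O
Why: DMAP-catalysed acetylation installs the final C2 acetate, which also protects O2 for the rest of the route.

Step 12
Reactants: 18 C2 acetate
Product: 19 keto aldehyde (C11 methyl ketone, C14 aldehyde)
Conditions: PdCl2 (10 mol %), CuCl, O2 (1 atm), DMF–H2O, 25 °C
Reagents that add atoms: water O
Why: Tsuji–Wacker oxidation by Markovnikov hydroxypalladation of the monosubstituted C11=C20 vinyl group gives the methyl ketone (C20 is the later C11 methyl), whereas the 1,1-disubstituted C5 alkene does not react under these conditions.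

Step 13
Reactants: 19 keto aldehyde (C11 methyl ketone, C14 aldehyde)
Product: 20 hydroxy sulfonylhydrazone (C9 hydroxyl free)
Conditions: 2-(trifluoromethyl)benzenesulfonohydrazide (1.05 equiv), PPTS (cat.), MeOH, 0 → 25 °C
Reagents that add atoms: 2-(trifluoromethyl)benzenesulfonohydrazide NNS(=O)(=O)c1ccccc1C(F)(F)F
Why: Hydrazone condensation at the aldehyde (faster than at the ketone flanked by the tertiary C10) with concurrent acid methanolysis of the triethylsilyl ether; masking C14 as the hydrazone prevents lactol formation with the freed C9 hydroxyl.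

Step 14
Reactants: 20 hydroxy sulfonylhydrazone (C9 hydroxyl free); 21 chlorodimethylvinylsilane
Product: 22 vinylsilyl ether (tethered precursor)
Conditions: imidazole, CH2Cl2, 0 °C
Reagents that add atoms: none
Why: Imidazole-promoted O-silylation attaches the temporary silicon tether to the C9 hydroxyl; the weakly nucleophilic sulfonylhydrazone N–H should not compete.

Step 15
Reactants: 22 vinylsilyl ether (tethered precursor)
Product: 25 silicon-tethered 7-oxabicyclo[2.2.1]heptane cycloadduct, via diazoalkane 23 (not isolated), via carbonyl ylide 24 (not isolated)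
Conditions: NaH (1.05 equiv), THF, 0 °C; then Rh2(OAc)4 (2 mol %), toluene, 25 → 60 °C
Reagents that add atoms: none
Why: Deprotonation and loss of arenesulfinate (Bamford–Stevens) release the neopentyl-type diazoalkane 23, Rh2(OAc)4 turns it into a carbene without β-hydrogen, and the lone pair of the C11 ketone oxygen captures it to give the cyclic carbonyl ylide 24, whose termini C14 and C11 add across the tethered vinylsilane to form C13–C14 and C11–C12. The closest known reaction type is the rhodium-catalysed tandem carbonyl ylide formation/intramolecular (3+2) cycloaddition of diazo ketones, here run with a sulfonylhydrazone-derived diazoalkane and a temporary silicon tether. Ring closures: the oxolane of the ylide closes by attack of the carbonyl oxygen on the carbene carbon (five-membered), the cycloaddition closes the carbocyclic six-membered ring as the boat of a 7-oxabicyclo[2.2.1]heptane, and the tether becomes a six-membered 1,2-oxasilinane spanning the endo positions of C10 and C12. Stereocentres: the tether on the β-oriented C9 oxygen can reach only the β-face of the planar ylide, so the oxygen bridge at C14 and C11 should end up α (trans to the C15 methyl), and the same constraint places silicon endo (β) at C12. Selectivity needed: the three-atom tether allows only the regiochemistry C12 to C11 and C13 to C14, which also matches the ylide polarity (nucleophilic C14 adds to the β-carbon of the vinylsilane), and ylide formation in a five-membered ring must outrun cyclopropanation of the C5 alkene and C–H insertion, as it normally does for ketone-tethered carbenes.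

Step 16
Reactants: 25 silicon-tethered 7-oxabicyclo[2.2.1]heptane cycloadduct
Product: 26 primary alcohol (C8 hydroxyl)
Conditions: DDQ, CH2Cl2–pH 7 buffer, 0 °C
Reagents that add atoms: none
Why: Oxidative cleavage of the 4-methoxybenzyl ether with DDQ under neutral conditions that leave the silyl ethers, the cyclic alkoxysilane and the alkene untouched.

Step 17
Reactants: 26 primary alcohol (C8 hydroxyl)
Product: 27 aldehyde (C8)
Conditions: Dess–Martin periodinane, NaHCO3, CH2Cl2, 0 °C
Reagents that add atoms: none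
Why: Dess–Martin oxidation gives the α-silyloxy aldehyde under buffered, non-epimerising conditions; it is used directly.

Step 18
Reactants: 27 aldehyde (C8); 28 allyl methoxymethyl ether
Product: 30 syn-alkoxyallylation adduct (C8 hydroxyl; C7 methoxymethyl ether; C6 vinyl), via allylborane 29 (not isolated)
Conditions: 28, s-BuLi, THF, −78 °C; (+)-Ipc2BOMe; BF3·OEt2; then 27, −78 °C; ethanolamine
Reagents that add atoms: none
Why: Brown alkoxyallylboration through a closed chair transition state, in which the (Z)-γ-alkoxyallyl geometry gives the 7,8-syn adduct and the isopinocampheyl groups derived from (−)-α-pinene should direct attack to the Re face of the aldehyde (reagent control), setting C7 as (S); the C8 carbinol is oxidised in the next step.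

Step 19
Reactants: 30 syn-alkoxyallylation adduct (C8 hydroxyl; C7 methoxymethyl ether; C6 vinyl)
Product: 31 ketone (C8)
Conditions: Dess–Martin periodinane, NaHCO3, CH2Cl2, 25 °C
Reagents that add atoms: none
Why: Dess–Martin oxidation of the secondary C8 alcohol gives the ketone flanked by the oxygen-bearing stereocentres C7 and C9.

Step 20
Reactants: 32 (S)-lactic acid; 33 pivalaldehyde
Product: 34 (2S,5S)-2-tert-butyl-5-methyl-1,3-dioxolan-4-one
Conditions: p-TsOH (cat.), pentane, reflux, water separator; recrystallisation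
Reagents that add atoms: none
Why: Acid-catalysed acetalisation under azeotropic removal of water; the cis-dioxolanone crystallises and stores the lactate configuration in the acetal centre.

Step 21
Reactants: 31 ketone (C8); 34 (2S,5S)-2-tert-butyl-5-methyl-1,3-dioxolan-4-one
Product: 36 tertiary aldol adduct (C8 hydroxyl; C17 in the dioxolanone), via lithium enolate 35 (not isolated)
Conditions: 34, LDA, THF–DMPU, −78 °C; then 31, −78 °C; AcOH
Reagents that add atoms: none
Why: Aldol addition of the dioxolanone enolate (self-regeneration of the lactate stereocentre: attack anti to the tert-butyl group sets C17) to the ketone, whose two α-C–O bonds both direct the nucleophile in the Felkin–Anh sense in the non-chelating solvent mixture, which should give the C8 configuration of the target.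

Step 22
Reactants: 36 tertiary aldol adduct (C8 hydroxyl; C17 in the dioxolanone)
Product: 38 γ-lactone (C7–O–C19; free C8 and C17 hydroxyls), via hydroxy dioxolanone 37 (not isolated)
Conditions: ZnBr2, n-PrSH, CH2Cl2, 0 °C; then PPTS (cat.), toluene, 50 °C
Reagents that add atoms: none
Why: Lewis acid–thiol cleavage of the methoxymethyl ether frees the C7 hydroxyl, which attacks the dioxolanone carbonyl (5-exo-trig acyl transfer) and expels pivalaldehyde to give the γ-lactone.

Step 23
Reactants: 38 γ-lactone (C7–O–C19; free C8 and C17 hydroxyls)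
Product: 39 C9 alcohol with C12 methoxydimethylsilyl group
Conditions: PPTS, MeOH, 25 °C
Reagents that add atoms: methanol CO
Why: Mild acid methanolysis opens the cyclic dialkyl(alkoxy)silane at its Si–O bond, freeing the C9 hydroxyl and leaving C12 as a methoxysilane, while the hindered tert-butyldimethylsilyl ether survives.

Step 24
Reactants: 39 C9 alcohol with C12 methoxydimethylsilyl group
Product: 40 C9 acetate (seco-diene)
Conditions: Ac2O, pyridine, DMAP (cat.), CH2Cl2, 0 °C
Reagents that add atoms: acetic anhydride CC(=O)OC(C)=O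
Why: Acetylation of the only secondary hydroxyl gives the final C9 acetate; the tertiary C8 and C17 hydroxyls should not react at 0 °C.

Step 25
Reactants: 40 C9 acetate (seco-diene)
Product: 41 ten-membered-ring (5Z)-alkene
Conditions: second-generation Grubbs catalyst (15 mol %), toluene (1 mM), 80 °C
Reagents that add atoms: none
Why: Ring-closing metathesis in which the catalyst loads on the monosubstituted C6 vinyl group and closes on the 1,1-disubstituted C5 alkene; the reaction is reversible and the cis ring alkene is the less strained cyclodecene, so the (5Z)-isomer is expected.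

Step 26
Reactants: 41 ten-membered-ring (5Z)-alkene
Product: 42 C3 alcohol with C12 fluorodimethylsilyl group
Conditions: HF·pyridine, pyridine, THF, 0 → 25 °C
Reagents that add atoms: hydrogen fluoride–pyridine F.c1ccncc1
Why: Fluoride cleavage of the tert-butyldimethylsilyl ether under buffered acidic conditions that disfavour acyl migration from O2; the methoxysilane on C12 becomes the fluorosilane, which is still oxidisable.

Step 27
Reactants: 42 C3 alcohol with C12 fluorodimethylsilyl group
Product: 43 C3 butyrate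
Conditions: (PrCO)2O, pyridine, DMAP (cat.), CH2Cl2, 0 °C
Reagents that add atoms: butyric anhydride CCCC(=O)OC(=O)CCC
Why: DMAP-catalysed acylation of the only free secondary hydroxyl (C3) installs the butyrate.

Step 28
Reactants: 43 C3 butyrate
Product: 44 12β-alcohol (oxygen bridge C11–O–C14 intact)
Conditions: H2O2 (30 %), KF, KHCO3, THF–MeOH, 25 °C
Reagents that add atoms: hydrogen peroxide OO
Why: Tamao–Fleming oxidation, in which hydroperoxide adds to the fluorosilane and C12 migrates from silicon to oxygen with retention, giving the 12β-alcohol already fixed by the tether.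

Step 29
Reactants: 44 12β-alcohol (oxygen bridge C11–O–C14 intact)
Product: 45 bridged ketone (C12 ketone)
Conditions: Dess–Martin periodinane, NaHCO3, CH2Cl2, 25 °C
Reagents that add atoms: none
Why: Dess–Martin oxidation of the only secondary alcohol gives the 7-oxabicyclo[2.2.1]heptan-2-one, in which the C11–O bond is α to the ketone and therefore reducible.

Step 30
Reactants: 45 bridged ketone (C12 ketone)
Product: 46 β-hydroxy ketone (C14 hydroxyl; C12 ketone; 11α-H)
Conditions: SmI2 (2.2 equiv), THF–MeOH, −78 °C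
Reagents that add atoms: none
Why: Reductive cleavage of an α-alkoxy ketone by SmI2 (ketyl, second electron transfer, expulsion of the C14 alkoxide), then kinetic protonation of the samarium enolate at C11 from the α-face, where the departing samarium alkoxide holds methanol and which lies anti to the C10 side chain and the C15 methyl, should give 11α-H.

Step 31
Reactants: 46 β-hydroxy ketone (C14 hydroxyl; C12 ketone; 11α-H)
Product: 47 target
Conditions: SmI2 (30 mol %), CH3CHO (8 equiv), THF, −10 °C
Reagents that add atoms: acetaldehyde CC=O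
Why: Evans–Tishchenko reduction, in which the C14 hydroxyl forms a samarium-bound hemiacetal with acetaldehyde that transfers hydride intramolecularly to the α-face of the C12 ketone through a six-membered transition state, should give the anti-1,3-diol with the acetate on O14 and the free 12β-hydroxyl.

**Compound list**

1 | ethyl glyoxylate | CCOC(=O)C=O | starting material
2 | isobutene | CC(C)=C | starting material
3 | ethyl (S)-2-hydroxy-4-methylpent-4-enoate | CCOC(=O)[C@@H](O)CC(C)=C | intermediate
4 | ethyl (S)-2-[(tert-butyldimethylsilyl)oxy]-4-methylpent-4-enoate | CCOC(=O)[C@@H](O[Si](C)(C)C(C)(C)C)CC(C)=C | intermediate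
5 | (S)-2-[(tert-butyldimethylsilyl)oxy]-4-methylpent-4-enal (C2–C5 and C16) | O=C[C@@H](O[Si](C)(C)C(C)(C)C)CC(C)=C | intermediate
6 | (R)-2-{[(4-methoxybenzyl)oxy]methyl}oxirane | COc1ccc(COC[C@H]2CO2)cc1 | starting material
7 | (R)-1-[(4-methoxybenzyl)oxy]but-3-en-2-ol | COc1ccc(COC[C@H](O)C=C)cc1 | intermediate
8 | (R)-triethyl({1-[(4-methoxybenzyl)oxy]but-3-en-2-yl}oxy)silane | COc1ccc(COC[C@H](O[Si](CC)(CC)CC)C=C)cc1 | intermediate
9 | allyl propionate | CCC(=O)OCC=C | starting material
10 | (R,E)-5-[(4-methoxybenzyl)oxy]-4-[(triethylsilyl)oxy]pent-2-en-1-yl propionate | CCC(=O)OC/C=C/[C@@H](O[Si](CC)(CC)CC)COCc1ccc(OC)cc1 | intermediate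
11 | lithium enolate of 10 (enolate geometry not defined) | CC=C(O[Li])OC/C=C/[C@@H](O[Si](CC)(CC)CC)COCc1ccc(OC)cc1 | intermediate
12 | aldol adduct: ester of the alcohol part of 10 with (3R,4S)-4-[(tert-butyldimethylsilyl)oxy]-3-hydroxy-2,6-dimethylhept-6-enoic acid (mixture at the α-methyl carbon, the later C1) | C=C(C)C[C@H](O[Si](C)(C)C(C)(C)C)[C@H](O)C(C)C(=O)OC/C=C/[C@@H](O[Si](CC)(CC)CC)COCc1ccc(OC)cc1 | intermediate
13 | O-trimethylsilyl ketene acetal of 12 with the C2 hydroxyl as trimethylsilyl ether (C2 cis to OSiMe3) | C/C([C@@H](O[Si](C)(C)C)[C@@H](O[Si](C)(C)C(C)(C)C)CC(C)=C)=C(/O[Si](C)(C)C)OC/C=C/[C@@H](O[Si](CC)(CC)CC)COCc1ccc(OC)cc1 | intermediate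
14 | trimethylsilyl ester of 15 with the C2 hydroxyl as trimethylsilyl ether | C[Si](C)(C)OC(=O)[C@](C)([C@@H](O[Si](C)(C)C)[C@@H](O[Si](C)(C)C(C)(C)C)CC(C)=C)[C@H](C=C)[C@@H](O[Si](CC)(CC)CC)COCc1ccc(OC)cc1 | intermediate
15 | (2S,3S,4R)-2-[(1R,2S)-2-[(tert-butyldimethylsilyl)oxy]-1-hydroxy-4-methylpent-4-en-1-yl]-5-[(4-methoxybenzyl)oxy]-2-methyl-4-[(triethylsilyl)oxy]-3-vinylpentanoic acid (C14 acid; C1, C2, C3, C9, C10 as in 47) | OC(=O)[C@](C)([C@@H](O)[C@@H](O[Si](C)(C)C(C)(C)C)CC(C)=C)[C@H](C=C)[C@@H](O[Si](CC)(CC)CC)COCc1ccc(OC)cc1 | intermediate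
16 | diol: 15 with the carboxyl reduced to CH2OH (C14) | OC[C@](C)([C@@H](O)[C@@H](O[Si](C)(C)C(C)(C)C)CC(C)=C)[C@H](C=C)[C@@H](O[Si](CC)(CC)CC)COCc1ccc(OC)cc1 | intermediate
17 | β-hydroxy aldehyde: 16 with C14 as CHO | O=C[C@](C)([C@@H](O)[C@@H](O[Si](C)(C)C(C)(C)C)CC(C)=C)[C@H](C=C)[C@@H](O[Si](CC)(CC)CC)COCc1ccc(OC)cc1 | intermediate
18 | C2 acetate of 17 | O=C[C@](C)([C@@H](OC(C)=O)[C@@H](O[Si](C)(C)C(C)(C)C)CC(C)=C)[C@H](C=C)[C@@H](O[Si](CC)(CC)CC)COCc1ccc(OC)cc1 | intermediate
19 | keto aldehyde: 18 with the vinyl group oxidised to acetyl (C11 ketone, C20 methyl) | O=C[C@](C)([C@@H](OC(C)=O)[C@@H](O[Si](C)(C)C(C)(C)C)CC(C)=C)[C@H](C(C)=O)[C@@H](O[Si](CC)(CC)CC)COCc1ccc(OC)cc1 | intermediate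
20 | (E)-2-(trifluoromethyl)benzenesulfonylhydrazone of 19 at C14 with free C9 hydroxyl | FC(F)(F)c1ccccc1S(=O)(=O)N/N=C/[C@](C)([C@@H](OC(C)=O)[C@@H](O[Si](C)(C)C(C)(C)C)CC(C)=C)[C@H](C(C)=O)[C@@H](O)COCc1ccc(OC)cc1 | intermediate
21 | chlorodimethylvinylsilane | C=C[Si](C)(C)Cl | starting material
22 | dimethylvinylsilyl ether of 20 at O9 | FC(F)(F)c1ccccc1S(=O)(=O)N/N=C/[C@](C)([C@@H](OC(C)=O)[C@@H](O[Si](C)(C)C(C)(C)C)CC(C)=C)[C@H](C(C)=O)[C@@H](O[Si](C)(C)C=C)COCc1ccc(OC)cc1 | intermediate
23 | diazoalkane (C14 diazo) from 22 | [N-]=[N+]=C[C@](C)([C@@H](OC(C)=O)[C@@H](O[Si](C)(C)C(C)(C)C)CC(C)=C)[C@H](C(C)=O)[C@@H](O[Si](C)(C)C=C)COCc1ccc(OC)cc1 | intermediate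
24 | cyclic carbonyl ylide (C14–O–C11 in a five-membered ring with C1 and C10) | CC1=[O+][CH-][C@](C)([C@@H](OC(C)=O)[C@@H](O[Si](C)(C)C(C)(C)C)CC(C)=C)[C@H]1[C@@H](O[Si](C)(C)C=C)COCc1ccc(OC)cc1 | intermediate
25 | cycloadduct: 7-oxabicyclo[2.2.1]heptane (O bridging C11 and C14, α) fused at C10–C11–C12 to a 2,2-dimethyl-1,2-oxasilinane (O on C9, Si on C12, β); C1 carries the C15 methyl and the C2(OAc)–C3(OTBS)–C4–C5(Me)=CH2 chain, C9 carries CH2OPMB | CC(=O)O[C@@H]([C@@H](O[Si](C)(C)C(C)(C)C)CC(C)=C)[C@@]1(C)[C@H]2O[C@@]3(C)[C@@H]1[C@H](COCc4ccc(OC)cc4)O[Si](C)(C)[C@H]3C2 | intermediate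
26 | primary alcohol: 25 without the 4-methoxybenzyl group (C8 hydroxyl) | CC(=O)O[C@@H]([C@@H](O[Si](C)(C)C(C)(C)C)CC(C)=C)[C@@]1(C)[C@H]2O[C@@]3(C)[C@@H]1[C@H](CO)O[Si](C)(C)[C@H]3C2 | intermediate
27 | aldehyde: 26 with C8 as CHO | CC(=O)O[C@@H]([C@@H](O[Si](C)(C)C(C)(C)C)CC(C)=C)[C@@]1(C)[C@H]2O[C@@]3(C)[C@@H]1[C@H](C=O)O[Si](C)(C)[C@H]3C2 | intermediate
28 | allyl methoxymethyl ether | C=CCOCOC | starting material
29 | [(Z)-3-(methoxymethoxy)allyl]diisopinocampheylborane from (−)-α-pinene | COCO/C=C\CB([C@H]1C[C@H]2C[C@@H]([C@@H]1C)C2(C)C)[C@H]1C[C@H]2C[C@@H]([C@@H]1C)C2(C)C | intermediate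
30 | adduct: 27 extended by C7 (S, methoxymethyl ether) and the C6 vinyl group, with a secondary C8 hydroxyl syn to O7 | CC(=O)O[C@@H]([C@@H](O[Si](C)(C)C(C)(C)C)CC(C)=C)[C@@]1(C)[C@H]2O[C@@]3(C)[C@@H]1[C@H]([C@H](O)[C@@H](OCOC)C=C)O[Si](C)(C)[C@H]3C2 | intermediate
31 | ketone: 30 with C8 as C=O | CC(=O)O[C@@H]([C@@H](O[Si](C)(C)C(C)(C)C)CC(C)=C)[C@@]1(C)[C@H]2O[C@@]3(C)[C@@H]1[C@H](C(=O)[C@@H](OCOC)C=C)O[Si](C)(C)[C@H]3C2 | intermediate
32 | (S)-lactic acid | C[C@H](O)C(=O)O | starting material
33 | pivalaldehyde | CC(C)(C)C=O | starting material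
34 | (2S,5S)-2-tert-butyl-5-methyl-1,3-dioxolan-4-one | C[C@@H]1O[C@H](C(C)(C)C)OC1=O | intermediate
35 | lithium enolate of 34 | CC1=C(O[Li])O[C@@H](C(C)(C)C)O1 | intermediate
36 | aldol adduct: 31 with C8 as tertiary alcohol bonded to C17 of the dioxolanone (C8 and C17 as in 47) | CC(=O)O[C@@H]([C@@H](O[Si](C)(C)C(C)(C)C)CC(C)=C)[C@@]1(C)[C@H]2O[C@@]3(C)[C@@H]1[C@H]([C@](O)([C@@H](OCOC)C=C)[C@@]4(C)O[C@H](C(C)(C)C)OC4=O)O[Si](C)(C)[C@H]3C2 | intermediate
37 | 36 with free C7 hydroxyl | CC(=O)O[C@@H]([C@@H](O[Si](C)(C)C(C)(C)C)CC(C)=C)[C@@]1(C)[C@H]2O[C@@]3(C)[C@@H]1[C@H]([C@](O)([C@@H](O)C=C)[C@@]4(C)O[C@H](C(C)(C)C)OC4=O)O[Si](C)(C)[C@H]3C2 | intermediate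
38 | γ-lactone (C7–O–C19(=O)–C17(Me)(OH)–C8(OH)) carrying the C6 vinyl group on C7, attached at C8 to C9 of the tricyclic silyl ether core | CC(=O)O[C@@H]([C@@H](O[Si](C)(C)C(C)(C)C)CC(C)=C)[C@@]1(C)[C@H]2O[C@@]3(C)[C@@H]1[C@H]([C@]4(O)[C@H](C=C)OC(=O)[C@]4(C)O)O[Si](C)(C)[C@H]3C2 | intermediate
39 | 38 with the Si–O9 bond opened: free C9 hydroxyl, C12 methoxydimethylsilyl (β) | CC(=O)O[C@@H]([C@@H](O[Si](C)(C)C(C)(C)C)CC(C)=C)[C@@]1(C)[C@@H]2C[C@H]([Si](C)(C)OC)[C@@](C)(O2)[C@@H]1[C@@H](O)[C@]4(O)[C@H](C=C)OC(=O)[C@]4(C)O | intermediate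
40 | C9 acetate of 39 | CC(=O)O[C@@H]([C@@H](O[Si](C)(C)C(C)(C)C)CC(C)=C)[C@@]1(C)[C@@H]2C[C@H]([Si](C)(C)OC)[C@@](C)(O2)[C@@H]1[C@@H](OC(C)=O)[C@]4(O)[C@H](C=C)OC(=O)[C@]4(C)O | intermediate
41 | macrocycle: briarane skeleton with (5Z)-alkene, C3 OTBS, C2 and C9 acetates, lactone diol, C11–O–C14 bridge, C12 methoxydimethylsilyl | CC(C)(C)[Si](C)(C)O[C@H]1C/C(C)=C\[C@@H]2OC(=O)[C@](C)(O)[C@]2(O)[C@H](OC(C)=O)[C@H]2[C@@]3(C)[C@@H]([Si](C)(C)OC)C[C@H](O3)[C@]2(C)[C@H]1OC(C)=O | intermediate
42 | 41 with free C3 hydroxyl and C12 fluorodimethylsilyl | O[C@H]1C/C(C)=C\[C@@H]2OC(=O)[C@](C)(O)[C@]2(O)[C@H](OC(C)=O)[C@H]2[C@@]3(C)[C@@H]([Si](C)(C)F)C[C@H](O3)[C@]2(C)[C@H]1OC(C)=O | intermediate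
43 | C3 butyrate of 42 | CCCC(=O)O[C@H]1C/C(C)=C\[C@@H]2OC(=O)[C@](C)(O)[C@]2(O)[C@H](OC(C)=O)[C@H]2[C@@]3(C)[C@@H]([Si](C)(C)F)C[C@H](O3)[C@]2(C)[C@H]1OC(C)=O | intermediate
44 | 43 with C12–Si replaced by 12β-OH | CCCC(=O)O[C@H]1C/C(C)=C\[C@@H]2OC(=O)[C@](C)(O)[C@]2(O)[C@H](OC(C)=O)[C@H]2[C@@]3(C)[C@@H](O)C[C@H](O3)[C@]2(C)[C@H]1OC(C)=O | intermediate
45 | bridged ketone: 44 with C12 as C=O | CCCC(=O)O[C@H]1C/C(C)=C\[C@@H]2OC(=O)[C@](C)(O)[C@]2(O)[C@H](OC(C)=O)[C@H]2[C@@]3(C)C(=O)C[C@H](O3)[C@]2(C)[C@H]1OC(C)=O | intermediate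
46 | 14-deacetyl-12-oxo compound: bridge opened, C14 α-OH, C12 ketone, C11 β-methyl (11α-H) | CCCC(=O)O[C@H]1C/C(C)=C\[C@@H]2OC(=O)[C@](C)(O)[C@]2(O)[C@H](OC(C)=O)[C@H]2[C@@H](C)C(=O)C[C@H](O)[C@]2(C)[C@H]1OC(C)=O | intermediate
47 | target, (1R,2R,3S,5Z,7S,8R,9R,10S,11R,12S,14S,17R) | CCCC(=O)O[C@H]1C/C(C)=C\[C@@H]2OC(=O)[C@](C)(O)[C@]2(O)[C@H](OC(C)=O)[C@H]2[C@@H](C)[C@@H](O)C[C@H](OC(C)=O)[C@]2(C)[C@H]1OC(C)=O | target

**Totals.** Total step count: 31. Longest linear sequence: 27 steps (steps 1–3, 7–19, 21–31; the branch through steps 4–6 is equally long).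

**Steps most likely to fail**

Step 15 (key step). What may go wrong: the non-stabilised carbene is diverted before the ketone captures it (azine formation from slowly released diazoalkane, addition of the hydrazone anion to the C11 ketone, N-silylation in step 14 that blocks salt formation). Fallback: the same diazoalkane is released thermally and without base from an N-aziridinylimine. The fallback sets out from keto aldehyde 19, which is condensed with racemic 1-amino-2-phenylaziridine (EtOH, 0 °C) to give the N-aziridinylimine F1 (two diastereomers at the aziridine carbon). PPTS in MeOH removes the triethylsilyl group to give the alcohol F2, and silylation with 21 and imidazole gives the vinylsilyl ether F3. Heating F3 in toluene at 90 °C with Rh2(OAc)4 fragments it to styrene and diazoalkane 23, which passes through ylide 24 and comes back to the route at 25.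

Step 25. What may go wrong: the ruthenium carbene fails to load on the C6 vinyl group, which sits on the acylated C7 next to the fully substituted C8, or it loads and then oligomerises faster than it closes on the 1,1-disubstituted alkene.

Step 21. What may go wrong: the basic lithium enolate enolises the doubly α-oxygenated ketone instead of adding, the hindered adduct reverts by retro-aldol on warming, or chelation by the methoxymethyl ether erodes the facial control. Fallback: a Lewis-acid-promoted Mukaiyama aldol replaces the basic enolate addition. The fallback sets out from dioxolanone 34, which is converted with LDA and TMSCl into the silyl enol ether F4. F4 is added to ketone 31 with BF3·OEt2 in CH2Cl2 at −78 °C, where addition is irreversible and non-chelating, and aqueous work-up comes back to the route at 36.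

**Further compounds**

F1 | step 15 | N-(2-phenylaziridin-1-yl)imine of keto aldehyde 19 at C14 (triethylsilyl ether intact; mixture at the aziridine carbon) | c1ccccc1C1CN1/N=C/[C@](C)([C@@H](OC(C)=O)[C@@H](O[Si](C)(C)C(C)(C)C)CC(C)=C)[C@H](C(C)=O)[C@@H](O[Si](CC)(CC)CC)COCc1ccc(OC)cc1
F2 | step 15 | F1 with free C9 hydroxyl | c1ccccc1C1CN1/N=C/[C@](C)([C@@H](OC(C)=O)[C@@H](O[Si](C)(C)C(C)(C)C)CC(C)=C)[C@H](C(C)=O)[C@@H](O)COCc1ccc(OC)cc1
F3 | step 15 | dimethylvinylsilyl ether of F2 at O9 | c1ccccc1C1CN1/N=C/[C@](C)([C@@H](OC(C)=O)[C@@H](O[Si](C)(C)C(C)(C)C)CC(C)=C)[C@H](C(C)=O)[C@@H](O[Si](C)(C)C=C)COCc1ccc(OC)cc1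
F4 | step 21 | (S)-2-tert-butyl-5-methyl-4-[(trimethylsilyl)oxy]-1,3-dioxole (silyl enol ether of 34) | CC1=C(O[Si](C)(C)C)O[C@@H](C(C)(C)C)O1
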